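Thursday's run, with the same charge and loading as the flasks asked about, is a progress curve of [free monomer], and we read it as pseudo-first-order with a fading rate constant: 0.323 h⁻¹ up to 1.00 h, but 0.104 h⁻¹ between 5.00 h and 8.00 h, about a third of the first.

| flask | free monomer | initiator | remark | time |
|---|---|---|---|---|
| Thursday's | 0.32 M | 0.5 mol% | run made earlier |  |
| Sunday's | 0.32 M | 0.25 mol% | run made earlier |  |
| Saturday's | 0.32 M | 0.38 mol% | run made earlier |  |
| zeta | 0.32 M (fed, over 4.00 h) | 0.5 mol% | a stirred flask in which free monomer is dosed at a steady rate over 4.00 h without added volume, worked up at 8.0 h | 8.0 h |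
| eta | 0.32 M | 0.5 mol% | a single well-mixed tank run continuously and read at steady state, 8.0 h in it on average |  |
| delta | 0.32 M | 0.5 mol% | everything together in a closed stirred flask, run for 8.0 h | 8.0 h |

- Thursday's (time / h: monomer in chains / %, free monomer / %): 1.00: 28.8, 72.4; 3.00: 55.5, 44.5; 5.00: 69.1, 31.6; 8.00: 77.2, 23.1
- Sunday's (time / h: monomer in chains / %, free monomer / %): 0.417: 10.3, 90.1; 0.833: 18.8, 81.3; 2.00: 34.7, 66.1; 5.00: 55.7, 44.0
- Saturday's (time / h: monomer in chains / %, free monomer / %): 0.667: 16.0, 82.2; 1.50: 32.7, 68.9; 3.00: 52.8, 49.8; 5.00: 62.1, 34.2

(each reading ± 1 percentage point)

- the stated concentrations are those of everything mixed, before any reaction; amounts are the same in each set-up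
- what was read earlier has a scatter of 1 percentage point, one standard deviation
- the feed brings no volume worth counting
- the earlier runs were made in a closed, stirred flask

1. the set-up with the highest amount of monomer in chains at the outlet or at the end, in percent of the free monomer put in ("none" if the first two lie within 2 percentage points) (zeta / eta / delta / none)
2. amount of monomer in chains at the outlet or at the end, in percent of the free monomer put in, zeta
3. amount of monomer in chains at the outlet or at the end, in percent of the free monomer put in, eta
4. amount of monomer in chains at the outlet or at the end, in percent of the free monomer put in, delta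

Our weak link is an assumption: that this rate follows the clock from the charging of the initiator, and not the amount of free monomer. Granting it, and taking the initiator as charged at the start in zeta, let f be Thursday's [free monomer] as a fraction of its start. A portion fed at time s then survives to a later time t as f(t)/f(s), so the integral over a steady feed closes: zeta's fraction after the feed is f(t) times the mean reciprocal of f during the feed. Taking f at 4.00 h as 37.5 %, the geometric mean of the neighbouring readings, and joining the reciprocals by straight lines, that mean is 1.82, and this factor is the feed penalty, the ratio of free monomer left in the fed flask to that left in the closed flask at one clock time after the feed has ended. Applied to Thursday's 23.1 %, it leaves 42.0 % in zeta, so our reckoning puts 58.0 % in chains, less than the 77.2 % read for delta's conditions.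

The forecast, a separate reckoning, says 57.5 % for zeta, 58.4 % for eta and 77 % for delta, and names delta as best, reasoning that “the monomer arrives as the initiator fades”; its second-order reading gave about 69 % for zeta.

The flask gives 58.3 % for zeta, 58.7 % for eta and 77.2 % for delta, so delta is best.

    free monomer + growing radical → monomer in chains + growing radical, rate k1*[growing radical]*[free monomer] (k = 76000 M⁻¹ min⁻¹)
    initiator → 2 initiating radical (k = 0.00620 min⁻¹)
    2 growing radical → dead chain (k = 2.80 × 10⁷ M⁻¹ s⁻¹)
    free monomer + initiating radical → growing radical + monomer in chains (k = 84000 M⁻¹ s⁻¹)

The weak link holds: growing radical stands at 3.65 × 10⁻⁸ M in zeta and 3.65 × 10⁻⁸ M in delta at 4.00 h, and at 1.74 × 10⁻⁸ M and 1.74 × 10⁻⁸ M at 8.00 h. Zeta's free monomer is 1.83 times delta's at that time, against a penalty of 1.82, and the neighbouring flask, zeta read at 5.0 h, holds 57.4 % free monomer, where the penalty on Thursday's 31.6 % gives 57.5 %. Zeta is not at rest at 8.00 h: by 80.0 h, with initiator at 0 % and growing radical at 2.51 × 10⁻¹³ M, its free monomer falls from 42 % to 27.2 %, still 1.83 times delta's 14.9 %, and monomer in chains reaches 72.8 %.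

The readings are calculated with constants of no real substance, and the scatter is random.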